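**Assumption:** the target has no stereocentre or stereo-axis, so no stereocontrol is needed; 1 and 5 are taken as catalogue building blocks.

**Retrosynthetic overview**
- The indole and pyrrole rings are bought intact with their bromines in place; only the central oxazole is built, and it is built last.
- The oxazole C4–C5 and O1–C2 bonds are made in one operation from an N-Boc indole-3-carbaldehyde (C5, O1) and a reagent TsCH2–N=C(SMe)–(5-bromopyrrol-2-yl) (C4, N3, C2).
- In that step the N-bound CH2 carbon, normally an N-acyliminium-type electrophile, acts as a sulfonyl-stabilised carbanion toward the aldehyde carbon; MeSH, sulfinic acid and Boc are lost in the same flask.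
- The reagent comes from 5-bromopyrrole-2-carboxamide by Mannich condensation with CH2O and sulfinate, thionation and S-methylation.
- The aldehyde comes from 6-bromo-4-methoxyindole by Vilsmeier formylation and Boc protection.

**Step 1**
Reactants: 1 6-bromo-4-methoxy-1H-indole
Product: 3 6-bromo-4-methoxy-1H-indole-3-carbaldehyde, via iminium chloride 2 (not isolated)
Conditions: POCl3, DMF, 0 °C to 40 °C; then aq. NaOH, 60 °C
Reagents that add atoms: N,N-dimethylformamide CN(C)C=O; water O
Why: Vilsmeier–Haack formylation attacks the enamine-like C3, the most nucleophilic indole position even with the 4-methoxy group present, and aqueous base hydrolyses iminium salt 2 to the aldehyde.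

**Step 2**
Reactants: 3 6-bromo-4-methoxy-1H-indole-3-carbaldehyde
Product: 4 tert-butyl 6-bromo-3-formyl-4-methoxy-1H-indole-1-carboxylate
Conditions: Boc2O, 4-(dimethylamino)pyridine (10 mol %), MeCN, rt
Reagents that add atoms: di-tert-butyl dicarbonate CC(C)(C)OC(=O)OC(=O)OC(C)(C)C
Why: Boc protection by nucleophilic-catalysed N-acylation removes the acidic N–H and switches off the vinylogous-amide deactivation of the aldehyde, both needed for the strong-base step 5.

**Step 3**
Reactants: 5 5-bromo-1H-pyrrole-2-carboxamide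
Product: 7 5-bromo-N-[(4-methylbenzenesulfonyl)methyl]-1H-pyrrole-2-carboxamide, via N-hydroxymethyl amide 6 (not isolated)
Conditions: (CH2O)n, 4-MeC6H4SO2Na, HCO2H/H2O, 50 °C
Reagents that add atoms: formaldehyde (from paraformaldehyde) C=O; sodium p-toluenesulfinate Cc1ccc(cc1)S(=O)[O-].[Na+]
Why: Three-component Mannich-type amidoalkylation, in which hemiaminal 6 ionises to an N-acyliminium ion that sulfinate traps at sulfur to give a crystalline α-amido sulfone, while the acyl- and bromo-deactivated pyrrole ring resists formaldehyde.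

**Step 4**
Reactants: 7 5-bromo-N-[(4-methylbenzenesulfonyl)methyl]-1H-pyrrole-2-carboxamide
Product: 8 5-bromo-N-[(4-methylbenzenesulfonyl)methyl]-1H-pyrrole-2-carbothioamide
Conditions: Lawesson's reagent (0.55 equiv), THF, 50 °C
Reagents that add atoms: Lawesson's reagent COc1ccc(cc1)P1(=S)SP(=S)(S1)c1ccc(OC)cc1
Why: Lawesson thionation (Wittig-like O/S exchange through a thiaoxaphosphetane) converts the secondary amide, the only reactive carbonyl, into the thioamide and leaves sulfone, bromide and pyrrole N–H untouched.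

**Step 5**
Reactants: 8 5-bromo-N-[(4-methylbenzenesulfonyl)methyl]-1H-pyrrole-2-carbothioamide; 4 tert-butyl 6-bromo-3-formyl-4-methoxy-1H-indole-1-carboxylate
Product: 12 6-bromo-3-[2-(5-bromo-1H-pyrrol-2-yl)-1,3-oxazol-5-yl]-4-methoxy-1H-indole, via thioimidate hydroiodide 9 (not isolated), via tosyl-oxazoline 10 (not isolated), via N-Boc oxazole 11 (not isolated)
Conditions: MeI (1.2 equiv), acetone, rt, then evaporate; LiN(iPr)2 (3.1 equiv), THF, −78 °C; 4, −78 °C to rt; then K2CO3, MeOH, 50 °C
Reagents that add atoms: none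
Why: Proposed new method: S-methylation makes 9, a C2-substituted analogue of TosMIC, and LiN(iPr)2 removes HI, the pyrrole N–H and then a proton of the CH2 flanked by sulfonyl and imino groups, giving a sulfonyl-stabilised 2-azaallyl carbanion in which the normally electrophilic N-acyliminium carbon is nucleophilic; this carbanion adds to the aldehyde carbon of 4 (C4–C5 bond), the alkoxide closes onto the thioimidate carbon with loss of MeS− to give 10 (diastereomer mixture, both stereocentres erased next), pyrrole-assisted loss of sulfinate aromatises it to 11, and methanolysis removes Boc; the closest known reaction type is the van Leusen oxazole synthesis with TosMIC and its N-(tosylmethyl)imino analogues such as TsCH2N=C(SMe)2.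

**Compound list**
1 | 6-bromo-4-methoxy-1H-indole | COc1cc(Br)cc2[nH]ccc12 | starting material
2 | N-[(6-bromo-4-methoxy-1H-indol-3-yl)methylidene]-N-methylmethanaminium chloride | COc1cc(Br)cc2[nH]cc(C=[N+](C)C)c12.[Cl-] | intermediate
3 | 6-bromo-4-methoxy-1H-indole-3-carbaldehyde | COc1cc(Br)cc2[nH]cc(C=O)c12 | intermediate
4 | tert-butyl 6-bromo-3-formyl-4-methoxy-1H-indole-1-carboxylate | COc1cc(Br)cc2n(C(=O)OC(C)(C)C)cc(C=O)c12 | intermediate
5 | 5-bromo-1H-pyrrole-2-carboxamide | NC(=O)c1ccc(Br)[nH]1 | starting material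
6 | 5-bromo-N-(hydroxymethyl)-1H-pyrrole-2-carboxamide | OCNC(=O)c1ccc(Br)[nH]1 | intermediate
7 | 5-bromo-N-[(4-methylbenzenesulfonyl)methyl]-1H-pyrrole-2-carboxamide | Cc1ccc(cc1)S(=O)(=O)CNC(=O)c1ccc(Br)[nH]1 | intermediate
8 | 5-bromo-N-[(4-methylbenzenesulfonyl)methyl]-1H-pyrrole-2-carbothioamide | Cc1ccc(cc1)S(=O)(=O)CNC(=S)c1ccc(Br)[nH]1 | intermediate
9 | methyl 5-bromo-N-[(4-methylbenzenesulfonyl)methyl]-1H-pyrrole-2-carbimidothioate hydroiodide (E/Z not defined) | CSC(=[NH+]CS(=O)(=O)c1ccc(C)cc1)c1ccc(Br)[nH]1.[I-] | intermediate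
10 | tert-butyl 6-bromo-3-[2-(5-bromo-1H-pyrrol-2-yl)-4-(4-methylbenzenesulfonyl)-4,5-dihydro-1,3-oxazol-5-yl]-4-methoxy-1H-indole-1-carboxylate (racemic diastereomer mixture) | COc1cc(Br)cc2n(C(=O)OC(C)(C)C)cc(C3OC(c4ccc(Br)[nH]4)=NC3S(=O)(=O)c3ccc(C)cc3)c12 | intermediate
11 | tert-butyl 6-bromo-3-[2-(5-bromo-1H-pyrrol-2-yl)-1,3-oxazol-5-yl]-4-methoxy-1H-indole-1-carboxylate | COc1cc(Br)cc2n(C(=O)OC(C)(C)C)cc(-c3cnc(-c4ccc(Br)[nH]4)o3)c12 | intermediate
12 | 6-bromo-3-[2-(5-bromo-1H-pyrrol-2-yl)-1,3-oxazol-5-yl]-4-methoxy-1H-indole (CNP0145233.0, achiral) | COc1cc(Br)cc2[nH]cc(-c3cnc(-c4ccc(Br)[nH]4)o3)c12 | target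

**Totals**
Total step count: 5. Longest linear sequence: 3 steps (1 → 3 → 4 → 12, or 5 → 7 → 8 → 12).

**Three steps most likely to fail, with fallbacks**

Step 5 (oxazole-forming cascade). The pyrrolide formed first may expel sulfinate before the carbanion is generated, or ring closure may stall on the anionic substrate. The fallback replaces the one-pot dianion cascade with a fully protected, stepwise monoanion sequence. It sets out from 9: aqueous NaHCO3 work-up gives the free thioimidate methyl 5-bromo-N-[(4-methylbenzenesulfonyl)methyl]-1H-pyrrole-2-carbimidothioate F1. Boc2O with catalytic 4-(dimethylamino)pyridine in MeCN then gives tert-butyl 2-bromo-5-{(methylsulfanyl)[(4-methylbenzenesulfonyl)methylimino]methyl}-1H-pyrrole-1-carboxylate F2. With no acidic N–H left, one equivalent of LiN(SiMe3)2 in THF at −78 °C gives the monoanion, which adds to 4 and cyclises with loss of methanethiolate to the isolable tert-butyl 6-bromo-3-[2-(5-bromo-1-(tert-butoxycarbonyl)pyrrol-2-yl)-4-(4-methylbenzenesulfonyl)-4,5-dihydro-1,3-oxazol-5-yl]-4-methoxy-1H-indole-1-carboxylate F3. 1,8-Diazabicyclo[5.4.0]undec-7-ene in THF at 50 °C eliminates sulfinic acid to give tert-butyl 6-bromo-3-[2-(5-bromo-1-(tert-butoxycarbonyl)pyrrol-2-yl)-1,3-oxazol-5-yl]-4-methoxy-1H-indole-1-carboxylate F4. K2CO3 in MeOH removes both Boc groups and the fallback comes back to the route at 12.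

Step 3 (Mannich condensation). Free formaldehyde in acid may hydroxymethylate the pyrrole ring at C4. The fallback separates amidoalkylation from sulfone formation and uses no free formaldehyde or formic acid. It sets out from 5: condensation with commercial 1-(hydroxymethyl)benzotriazole (toluene, reflux, water removal, catalytic 4-MeC6H4SO3H) gives N-(1H-benzotriazol-1-ylmethyl)-5-bromo-1H-pyrrole-2-carboxamide F5. Sodium p-toluenesulfinate in DMF at 80 °C then displaces benzotriazole through the N-acylimine, and the fallback comes back to the route at 7.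

Step 4 (thionation). Heating the α-amido sulfone with Lawesson's reagent may cause loss of sulfinate (retro-Mannich) or incomplete O/S exchange. The fallback avoids sulfur altogether. It sets out from 7: O-methylation with Me3OBF4 in CH2Cl2 at rt, followed by cold aqueous NaHCO3, gives methyl 5-bromo-N-[(4-methylbenzenesulfonyl)methyl]-1H-pyrrole-2-carbimidate F6. F6 takes the place of 9 in the step 5 cascade (LiN(iPr)2, 2.1 equiv, then 4), with methoxide as the leaving group in ring closure, and the fallback comes back to the route at 10, which goes on to 12 as in step 5.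

**Further compounds**
F1 | step 5 | methyl 5-bromo-N-[(4-methylbenzenesulfonyl)methyl]-1H-pyrrole-2-carbimidothioate | CSC(=NCS(=O)(=O)c1ccc(C)cc1)c1ccc(Br)[nH]1
F2 | step 5 | tert-butyl 2-bromo-5-{(methylsulfanyl)[(4-methylbenzenesulfonyl)methylimino]methyl}-1H-pyrrole-1-carboxylate | CSC(=NCS(=O)(=O)c1ccc(C)cc1)c1ccc(Br)n1C(=O)OC(C)(C)C
F3 | step 5 | tert-butyl 6-bromo-3-[2-(5-bromo-1-(tert-butoxycarbonyl)pyrrol-2-yl)-4-(4-methylbenzenesulfonyl)-4,5-dihydro-1,3-oxazol-5-yl]-4-methoxy-1H-indole-1-carboxylate (racemic diastereomer mixture) | COc1cc(Br)cc2n(C(=O)OC(C)(C)C)cc(C3OC(c4ccc(Br)n4C(=O)OC(C)(C)C)=NC3S(=O)(=O)c3ccc(C)cc3)c12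
F4 | step 5 | tert-butyl 6-bromo-3-[2-(5-bromo-1-(tert-butoxycarbonyl)pyrrol-2-yl)-1,3-oxazol-5-yl]-4-methoxy-1H-indole-1-carboxylate | COc1cc(Br)cc2n(C(=O)OC(C)(C)C)cc(-c3cnc(-c4ccc(Br)n4C(=O)OC(C)(C)C)o3)c12
F5 | step 3 | N-(1H-benzotriazol-1-ylmethyl)-5-bromo-1H-pyrrole-2-carboxamide | O=C(NCn1nnc2ccccc12)c1ccc(Br)[nH]1
F6 | step 4 | methyl 5-bromo-N-[(4-methylbenzenesulfonyl)methyl]-1H-pyrrole-2-carbimidate | COC(=NCS(=O)(=O)c1ccc(C)cc1)c1ccc(Br)[nH]1
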